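The vessel is a closed, stirred flask at constant temperature, in which free enzyme turns starting material and second substrate into target.

in all of them: starting material 0.10 M

| run | second substrate | free enzyme | remark | time |
|---|---|---|---|---|
| green | 0.050 M | 5 µM | run made earlier |  |
| teal | 0.050 M | 20 µM | run made earlier |  |
| blue | 0.075 M | 10 µM | run made earlier |  |
| flask | 0.0500 M | 10 µM |  | 2.5 min |

| run | time / s | target / % | starting material / % |
|---|---|---|---|
| green | 40.0 | 12.5 | 87.5 |
| green | 60.0 | 17.2 | 83.2 |
| green | 80.0 | 21.1 | 79.2 |
| green | 120 | 26.8 | 72.5 |
| teal | 40.0 | 30.2 | 69.2 |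
| teal | 60.0 | 35.8 | 63.1 |
| teal | 80.0 | 40.6 | 59.6 |
| teal | 120 | 45.4 | 55.7 |
| blue | 40.0 | 27.5 | 72.2 |
| blue | 60.0 | 34.9 | 64.4 |
| blue | 80.0 | 41.5 | 60.0 |
| blue | 120 | 49.6 | 51.0 |

(readings scatter by 0.5 percentage points)

* time, not beyond 2.5 min, at which the flask holds most target
* the amount of target, in percent of the starting material charged, at that time

- the numbers in the tables scatter by 0.5 percentage points (one standard deviation)

Read the teal table row by row, since the flask has the same substrate charges as teal and half its enzyme. If the rate goes with enzyme, then at these substrate charges equal enzyme charge times time gives equal target, so 2.5 min in the flask becomes 75.0 s in teal. This is the teal clock: time multiplied by a flask's enzyme charge and divided by teal's, at teal's substrate charges.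

Test it on green. Its last row, 120 s, reads 30.0 s on the teal clock, and its 26.8% of target lies below teal's first row, 30.2% at 40.0 s, in line with a rising curve.

Teal's next two rows, 35.8% at 60.0 s and 40.6% at 80.0 s, bracket the flask's end on the teal clock, and straight interpolation gives me 39.4%. Teal's last row still gains, reaching 45.4% at 120 s, later than 75.0 s and below the 50.0% allowed by the second substrate, the limiting reagent. So I would take the end of the time allowed.

The forecast says 2.5 min and 39.7%, a little above my reading, holding that target “should still be rising at 2.5 min”.

The flask gives 2.50 min and 40.0%.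

    starting material + free enzyme ⇌ first complex (K = 160 M⁻¹, k = 6.20 × 10⁵ M⁻¹ s⁻¹)
    first complex ⇌ loaded enzyme + first product (K = 0.0400 M, k = 750 s⁻¹)
    second substrate + loaded enzyme ⇌ second complex (K = 7.40 M⁻¹, k = 1.00 × 10⁵ M⁻¹ s⁻¹)
    second complex → free enzyme + target (k = 330 s⁻¹)
    2 first complex ⇌ resting dimer (K = 68000 M⁻¹, k = 3300 M⁻¹ s⁻¹)

The flask's 40.0% lies between the two teal readings around 75.0 s. The neighbour with 6.00 µM of free enzyme reads 45.0 s on the teal clock, and its 33.1% lies between teal's rows at 40.0 s and 60.0 s. In the flask, the slowest mode's half-life at the end, 1.17 min, is shorter than 2.5 min, and the gap to the 50.0% that the charges allow shrinks from 20 percentage points at 1.25 min to 10 points at 2.50 min. At 25.0 min the flask holds 50.0% of target, with 0% of the second substrate left.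

Readings and results are calculated for substances that don't exist; the scatter is artificial.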